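Retrosynthesis: the two ester C–O bonds are cut first (C3–O with inversion, C9–O), then the C7–C11 bond, the C9–O bond and the C10–H bond of ring B, which leads back to a Δ9(10)-en-8-one.
Ring A (C1–C5, C10) is then contracted: the C4–C5 bond is cut and C5 is re-joined to C3, giving a hydrindane whose cyclopentane C5–C3–C2–C1–C10 carries a tertiary carbinol at C3 with an exocyclic CH(CH3)OMs group (C4, C15).
Forward: ring B and the quaternary C5 come ready-made in (S)-Hajos–Parrish ketone; ethylidenation and cis-hydroxylation build the diol, the mesylate is made, and the five-to-six ring expansion gives ring A with the C4 methyl and C3 carbonyl in place; ring B is then finished by enolate chemistry and the esters go on last.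
What makes the event possible: carbinol carbon C3 sits next to the fully substituted ring-fusion carbon C5, whose bond to C3 can swing onto the neighbouring secondary mesylate carbon C4 while the oxygen on C3 becomes the ketone.
Stereochemistry: C5 from the starting ketone (retention in the shift); C4 by inversion at the (R)-mesylate; C3 by α-face hydride, then Mitsunobu inversion; C10 by dissolving-metal reduction; C9 by α-face Rubottom oxidation; C7 equatorial.
Key step: step 4

Remark: the SMILES is read as the 10αH (trans-fused) eremophilane with 4β,5β-dimethyl, 3α- and 9α-acyloxy and 7α-isopropenyl groups; eremophilane numbering and α/β (β = face of the C5 methyl) are used for every compound, hydrindanes included.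

Step 1
Reactants: 1 (S)-Hajos–Parrish ketone; 2 ethyltriphenylphosphonium bromide
Product: 3 (Z)-ethylidene enone
Conditions: 2 (2.5 equiv), KOtBu (2.5 equiv), THF, 0 to 50 °C; aq. NH4Cl, then 1 M HCl/THF, rt
Reagents that add atoms: ethyltriphenylphosphonium bromide CC[P+](c1ccccc1)(c1ccccc1)c1ccccc1.[Br-]
Why: Wittig olefination, in which the unstabilised ylide should attack only the saturated cyclopentanone because the conjugated ketone is less electrophilic and is held as its potassium dienolate by the excess base (re-conjugated by the acid wash), and which should give the Z-alkene with the new methyl group cis to the quaternary C5, as such ylides do with ketones flanked by a quaternary carbon.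

Step 2
Reactants: 3 (Z)-ethylidene enone; 4 silver acetate
Product: 7 3β-hydroxy-(4R)-hydroxy diol, via iodo acetate 5 (not isolated), via hydroxy acetate 6 (not isolated)
Conditions: I2 (1.05 equiv), AgOAc (2.3 equiv), AcOH, rt; AcOH/H2O, 90 °C; then K2CO3, MeOH, rt
Reagents that add atoms: silver acetate CC(=O)[O-].[Ag+]
Why: Woodward cis-hydroxylation, in which the iodonium ion forms on the open α-face, acetate opens it anti and the neighbouring acetoxy group displaces iodide to an acetoxonium ion lying wholly on the β-face, so that hydrolysis gives the cis-diol on the face of the C5 methyl (the face OsO4 would not reach), which places the tertiary OH β, the side chain α and makes the secondary carbinol C4 (R).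

Step 3
Reactants: 7 3β-hydroxy-(4R)-hydroxy diol; 8 methanesulfonyl chloride
Product: 9 (4R)-mesylate of the tertiary alcohol
Conditions: MsCl (1.2 equiv), Et3N, CH2Cl2, −30 °C
Reagents that add atoms: methanesulfonyl chloride CS(=O)(=O)Cl
Why: Sulfonylation of the secondary alcohol, chemoselective because the tertiary neopentyl alcohol does not react at low temperature, with no stereocenter touched.

Step 4
Reactants: 9 (4R)-mesylate of the tertiary alcohol
Product: 10 cis-4β,5β-dimethyl enedione
Conditions: Et2AlCl (3 equiv), CH2Cl2, −78 to 0 °C; aq. KNaC4H4O6 work-up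
Reagents that add atoms: none
Why: Et2AlCl turns the tertiary alcohol into an aluminium alkoxide and pulls on the mesylate, and the C3–C5 bond of the cyclopentane, held anti-periplanar to the C4–OMs bond, shifts from C3 to C4 while the alkoxide collapses to the C3 ketone (semipinacol rearrangement of a β-mesyloxy alcohol; the closest ring-size analogy is the D-homoannulation of 17-hydroxy-20-sulfonyloxy steroids). No ring is closed from a chain: the five-membered ring C5–C3–C2–C1–C10 takes up the exocyclic carbon C4 between C5 and C3 by a 1,2-alkyl shift and becomes the six-membered ring A. C5 migrates with retention and keeps the configuration of the starting ketone, and C4 is inverted, so the (R)-mesylate gives the 4β-methyl group cis to the C5 methyl. The selectivity needed is migration of the quaternary C5 and not of the CH2 carbon C2, nor closure to the epoxide: with the side chain on the α-face, the rotamer that puts the mesylate anti to C5 has only H between the two ring carbons and the methyl pointing outward, whereas C2 migration needs that methyl wedged between them; C5 is also the better migrating group, and the aluminium-bound oxygen in a non-basic medium is a poor nucleophile for epoxide closure. The enone and the rest of ring B are spectators.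

Step 5
Reactants: 10 cis-4β,5β-dimethyl enedione
Product: 11 3β-hydroxy enone
Conditions: LiAlH(OtBu)3 (1.2 equiv), THF, −78 to −30 °C
Reagents that add atoms: none
Why: Chemoselective hydride reduction, in which the bulky alkoxyaluminium hydride reduces the saturated C3 ketone but not the β,β-disubstituted enone and approaches C3 from the α-face (equatorial attack) because the β-axial path is blocked by the syn-axial C5 methyl, giving the axial 3β-alcohol.

Step 6
Reactants: 11 3β-hydroxy enone; 12 tert-butyldimethylsilyl trifluoromethanesulfonate
Product: 14 bis-silyl enol ether, via dilithium alkoxide enolate 13 (not isolated)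
Conditions: Li (4 equiv), NH3/THF, −78 °C; isoprene; NH3 evaporated; TBSOTf (3 equiv), Et3N, THF, −78 to 0 °C
Reagents that add atoms: tert-butyldimethylsilyl trifluoromethanesulfonate CC(C)(C)[Si](C)(C)OS(=O)(=O)C(F)(F)F
Why: Dissolving-metal enone reduction with enolate trapping (reductive silylation), in which C10 is protonated axially from the α-face (the substrate hydroxyl is the internal proton donor) to give the trans ring fusion and the regiospecific C8–C9 lithium enolate and the C3 alkoxide are both capped on oxygen.

Step 7
Reactants: 14 bis-silyl enol ether; 15 3-chloroperoxybenzoic acid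
Product: 17 3β,9α-bis(silyloxy) ketone, via silyloxy epoxide 16 (not isolated)
Conditions: mCPBA (1.1 equiv), CH2Cl2, −20 to 0 °C
Reagents that add atoms: 3-chloroperoxybenzoic acid O=C(OO)c1cccc(Cl)c1
Why: Rubottom oxidation, in which the peracid epoxidises the electron-rich silyl enol ether from the α-face (the β-face of C9 is shielded by the syn-axial C5 methyl) and the silyloxy epoxide opens with 1,4-silyl shift to the 9α-silyloxy ketone, whose equatorial oxygen is also the thermodynamically preferred epimer.

Step 8
Reactants: 17 3β,9α-bis(silyloxy) ketone; 18 2-bromopropene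
Product: 20 7α-isopropenyl ketone, via lithium enolate 19 (not isolated)
Conditions: LiN(SiMe3)2 (2.2 equiv), Pd2(dba)3 (2.5 mol%), P(t-Bu)3 (6 mol%), 2-bromopropene (1.5 equiv), toluene/THF, rt; AcOH/THF, −78 °C
Reagents that add atoms: 2-bromopropene CC(Br)=C
Why: Palladium-catalysed α-alkenylation of a ketone enolate (the alkenyl counterpart of ketone α-arylation), in which the base can enolise only toward the C7 methylene (C9 is a shielded silyloxy methine), zerovalent palladium inserts into 2-bromopropene and reductive elimination forms the C7–C11 bond, the product rests as its lithium dienolate until the cold acid quench protonates C7, and the equatorial 7α-isopropenyl epimer is expected because the axial one would be syn-axial to the C5 methyl.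

Step 9
Reactants: 20 7α-isopropenyl ketone
Product: 21 3β,9α-diol
Conditions: 48% aq. HF, MeCN, 0 °C to rt
Reagents that add atoms: none
Why: Fluoride desilylation under acidic conditions, which should remove both silyl ethers (the hindered axial one included) without a base that could move the isopropenyl double bond into conjugation or epimerise C7 and C9.

Step 10
Reactants: 21 3β,9α-diol; 22 (E)-2-methylbut-2-enoyl chloride
Product: 23 9α-tiglate 3β-alcohol
Conditions: tigloyl chloride (1.2 equiv), pyridine, DMAP (cat.), CH2Cl2, 0 °C
Reagents that add atoms: (E)-2-methylbut-2-enoyl chloride C/C=C(\C)C(Cl)=O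
Why: DMAP-catalysed acylation that should be site-selective for the equatorial C9 hydroxyl of the α-ketol, since the axial 3β-hydroxyl is syn-axial to the C5 methyl and flanked by the C4 methyl, with the stable E-geometry of the acyl group kept.

Step 11
Reactants: 23 9α-tiglate 3β-alcohol; 24 3-methylbut-2-enoic acid
Product: 25 CNP0164025.1
Conditions: PPh3, DIAD, toluene, 0 °C to rt
Reagents that add atoms: 3-methylbut-2-enoic acid CC(C)=CC(=O)O
Why: Mitsunobu esterification, in which the axial 3β-alcohol is activated as its oxyphosphonium ion and displaced by the carboxylate from the α-face with inversion, setting the equatorial 3α-ester under near-neutral conditions that spare the α-acyloxy ketone and the isopropenyl group (elimination is the competing path).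

Compound list
1 | (S)-Hajos–Parrish ketone, (7aS)-7a-methyl-2,3,7,7a-tetrahydro-1H-indene-1,5(6H)-dione | O=C1C=C2CCC(=O)[C@@]2(C)CC1 | starting material
2 | ethyltriphenylphosphonium bromide | CC[P+](c1ccccc1)(c1ccccc1)c1ccccc1.[Br-] | starting material
3 | (Z)-1-ethylidene-7a-methyl-1,2,3,6,7,7a-hexahydro-5H-inden-5-one of the (S)-series (ethylidene methyl cis to the quaternary carbon) | O=C1C=C2CC/C(=C/C)[C@@]2(C)CC1 | intermediate
4 | silver acetate | CC(=O)[O-].[Ag+] | starting material
5 | iodo acetate (tertiary α-iodide, secondary (R)-acetate) | O=C1C=C2CC[C@](I)([C@@H](C)OC(C)=O)[C@@]2(C)CC1 | intermediate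
6 | hydroxy acetate (cis-β-diol monoacetate) | O=C1C=C2CC[C@@](O)([C@@H](C)OC(C)=O)[C@@]2(C)CC1 | intermediate
7 | 1β-hydroxy-1α-[(1R)-1-hydroxyethyl]-7aβ-methyl-1,2,3,6,7,7a-hexahydro-5H-inden-5-one | O=C1C=C2CC[C@@](O)([C@@H](C)O)[C@@]2(C)CC1 | intermediate
8 | methanesulfonyl chloride | CS(=O)(=O)Cl | starting material
9 | 1β-hydroxy-1α-[(1R)-1-(methanesulfonyloxy)ethyl]-7aβ-methyl-1,2,3,6,7,7a-hexahydro-5H-inden-5-one | O=C1C=C2CC[C@@](O)([C@@H](C)OS(C)(=O)=O)[C@@]2(C)CC1 | intermediate
10 | cis-4a,5-dimethyl-3,4,4a,5,7,8-hexahydronaphthalene-2,6-dione (11,12,13-trinoreremophil-9-ene-3,8-dione, 4β,5β-dimethyl) | C1C[C@]2(C)[C@@H](C)C(=O)CCC2=CC1=O | intermediate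
11 | 3β-hydroxy-11,12,13-trinoreremophil-9-en-8-one | C1C[C@]2(C)[C@@H](C)[C@@H](O)CCC2=CC1=O | intermediate
12 | tert-butyldimethylsilyl trifluoromethanesulfonate | CC(C)(C)[Si](C)(C)OS(=O)(=O)C(F)(F)F | starting material
13 | dilithium 3β-alkoxide C8–C9 enolate (10αH) | C1C[C@]2(C)[C@@H](C)[C@@H](O[Li])CC[C@H]2C=C1O[Li] | intermediate
14 | 3β,8-bis(tert-butyldimethylsilyloxy)-10αH-11,12,13-trinoreremophil-8-ene | C1C[C@]2(C)[C@@H](C)[C@@H](O[Si](C)(C)C(C)(C)C)CC[C@H]2C=C1O[Si](C)(C)C(C)(C)C | intermediate
15 | 3-chloroperoxybenzoic acid | O=C(OO)c1cccc(Cl)c1 | starting material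
16 | 8α,9α-epoxide of 14 | C1C[C@]2(C)[C@@H](C)[C@@H](O[Si](C)(C)C(C)(C)C)CC[C@H]2[C@@H]3O[C@]13O[Si](C)(C)C(C)(C)C | intermediate
17 | 3β,9α-bis(tert-butyldimethylsilyloxy)-10αH-11,12,13-trinoreremophilan-8-one | C1C[C@]2(C)[C@@H](C)[C@@H](O[Si](C)(C)C(C)(C)C)CC[C@H]2[C@H](O[Si](C)(C)C(C)(C)C)C1=O | intermediate
18 | 2-bromopropene | CC(Br)=C | starting material
19 | lithium C7–C8 enolate of 17 | [Li]OC1=CC[C@]2(C)[C@@H](C)[C@@H](O[Si](C)(C)C(C)(C)C)CC[C@H]2[C@@H]1O[Si](C)(C)C(C)(C)C | intermediate
20 | 3β,9α-bis(tert-butyldimethylsilyloxy)-10αH-eremophil-11-en-8-one (7α-isopropenyl) | C=C(C)[C@@H]1C[C@]2(C)[C@@H](C)[C@@H](O[Si](C)(C)C(C)(C)C)CC[C@H]2[C@H](O[Si](C)(C)C(C)(C)C)C1=O | intermediate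
21 | 3β,9α-dihydroxy-10αH-eremophil-11-en-8-one | C=C(C)[C@@H]1C[C@]2(C)[C@@H](C)[C@@H](O)CC[C@H]2[C@H](O)C1=O | intermediate
22 | (E)-2-methylbut-2-enoyl chloride (tigloyl chloride) | C/C=C(\C)C(Cl)=O | starting material
23 | 3β-hydroxy-9α-tigloyloxy-10αH-eremophil-11-en-8-one | C=C(C)[C@@H]1C[C@]2(C)[C@@H](C)[C@@H](O)CC[C@H]2[C@H](OC(=O)/C(C)=C/C)C1=O | intermediate
24 | 3-methylbut-2-enoic acid (senecioic acid) | CC(C)=CC(=O)O | starting material
25 | CNP0164025.1, 3α-(3-methylbut-2-enoyloxy)-9α-tigloyloxy-10αH-eremophil-11-en-8-one | C=C(C)[C@@H]1C[C@]2(C)[C@@H](C)[C@H](OC(=O)C=C(C)C)CC[C@H]2[C@H](OC(=O)/C(C)=C/C)C1=O | target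

Total step count: 11. Longest linear sequence: 11 steps (from 1).

Steps most likely to fail

Step 4. What may go wrong: the ring CH2 carbon C2 migrates in place of C5, or the alkoxide closes onto the mesylate carbon (epoxide formation). Fallback, from diol 7 back to 10: Dess–Martin periodinane would oxidise the secondary alcohol to the methyl ketol F1. BF3·OEt2 in Ac2O/AcOH would then bring about the α-ketol (acyloin) rearrangement, in which the quaternary carbon shifts to the acetyl carbon (ring expansion five to six, the course expected for a hydroxyl cis and an acyl group trans to the angular methyl) and the new tertiary alcohol is acetylated, giving the acetoxy ketone F2 (its C4 configuration is of no consequence). SmI2 in THF/MeOH at −78 °C would cleave the α-acetoxy group, and the samarium enolate would take its proton at C4 from the α-face, giving 10 with the 4β-methyl group.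

Step 2. What may go wrong: opening of the iodonium ion is diverted into a shift of the angular methyl or into elimination at the cation-like C3, or attack on the hindered β-face is too slow. Fallback, from 1 back to 7: ethane-1,2-dithiol and BF3·OEt2 in MeOH would convert only the conjugated carbonyl into the dithiolane F3. 1-Ethoxyvinyllithium (from ethyl vinyl ether and t-BuLi, with CeCl3) would add to the cyclopentanone from the α-face, and oxalic acid work-up would free the methyl ketone, giving the ketol dithiolane F4. Zn(BH4)2 in Et2O at −78 °C would reduce this ketone under chelate control to the (R)-carbinol, the diol dithiolane F5. MeI and NaHCO3 in aqueous MeCN would remove the dithiolane and return diol 7.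

Step 8. What may go wrong: the new double bond moves into conjugation with the ketone, the dienolate is protonated from the wrong face at C7, or the hindered enolate stalls the catalyst. Fallback, from 17 back to 20: LiN(iPr)2, then ZnCl2 and acetone at −78 °C, would give the aldol F6 with the C–C bond formed on the α-face. SOCl2 in pyridine at −20 °C would dehydrate it toward the methyl groups without enolising the ketone and return 20.

Further compounds
F1 | step 4 | 1α-acetyl-1β-hydroxy-7aβ-methyl-1,2,3,6,7,7a-hexahydro-5H-inden-5-one | O=C1C=C2CC[C@@](O)(C(C)=O)[C@@]2(C)CC1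
F2 | step 4 | 4-acetoxy-4,5β-dimethyl-11,12,13-trinoreremophil-9-ene-3,8-dione | C1C[C@]2(C)[C@@](C)(OC(C)=O)C(=O)CCC2=CC1=O
F3 | step 2 | C8 1,3-dithiolane of 1 | S1CCSC12C=C3CCC(=O)[C@@]3(C)CC2
F4 | step 2 | C8 1,3-dithiolane of the 1α-acetyl-1β-hydroxy ketol | S1CCSC12C=C3CC[C@@](O)(C(C)=O)[C@@]3(C)CC2
F5 | step 2 | C8 1,3-dithiolane of diol 7 | S1CCSC12C=C3CC[C@@](O)([C@@H](C)O)[C@@]3(C)CC2
F6 | step 8 | 7α-(2-hydroxypropan-2-yl)-3β,9α-bis(tert-butyldimethylsilyloxy)-10αH-11,12,13-trinoreremophilan-8-one | CC(C)(O)[C@@H]1C[C@]2(C)[C@@H](C)[C@@H](O[Si](C)(C)C(C)(C)C)CC[C@H]2[C@H](O[Si](C)(C)C(C)(C)C)C1=O
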